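The chair opened on a small charge: Monday's flask took 0.40 equiv of reagent on 0.40 M of solid substrate, Tuesday's took 1.6 equiv, and the meeting was to place a flask between them.

all flasks: solid substrate 0.40 M

| run | reagent | remark | time |
|---|---|---|---|
| Monday's | 0.40 equiv | run made earlier |  |
| Tuesday's | 1.6 equiv | run made earlier |  |
| flask | 0.800 equiv |  | 25 h |

| Monday's: time / h | Monday's: target / % | Tuesday's: time / h | Tuesday's: target / % |
|---|---|---|---|
| 2.00 | 6.3 | 2.00 | 22.4 |
| 3.00 | 9.3 | 3.00 | 34.1 |
| 6.00 | 15.6 | 6.00 | 49.6 |
| 10.0 | 18.9 | 10.0 | 58.7 |
| 15.0 | 21.0 | 15.0 | 65.8 |
| 25.0 | 25.8 | 25.0 | 74.0 |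

(scatter of a reading: 0.5 percentage points)

- east: doubling the amount of reagent, all else as stated
- south-west: doubling the solubility of the solid substrate, all else as stated
- north-west: doubling the dissolution coefficient of the solid substrate, all else as stated

- as a solid, counted per litre of solution: solid substrate
- the numbers in the tables scatter with a standard deviation of 0.5 percentage points
- at the start none of the solid substrate is in solution

- target at 25 h, in percent of the solid substrate charged
- the change that raises the amount of target at 25 h, in percent of the solid substrate charged most ("none" if none brings more than 2 percentage points) (east / south-west / north-west / none)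
- amount of target at 25 h, in percent of the solid substrate charged, after east

The kineticist proposed reading each run as φ, the target formed as a fraction of the reagent charged. At 2.00 h, she reported, φ stood at 15.8% on Monday and 14.0% on Tuesday, so early target followed the reagent charge. At 25.0 h the two had parted: Tuesday's φ stood at 46.2%, and Monday's was higher, at 64.5%.

The process chemist noted that this flask's charge is twice Monday's and half of Tuesday's, and argued for their geometric mean, the reagent yield expected of this flask at 25 h, 54.6%. With reagent as limiting reagent, that made 43.7% target.

The chair recorded that east reproduces Tuesday's recipe, reading 74.0%, a gain of 30 percentage points. If the solid-side changes lifted this flask to Monday's φ, target would reach 51.6%, a gain of 7.9 points, less than east.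

The forecast gave 45% (40% to 50%), higher than the meeting's 43.7%, and 74% after east (73% to 75%), concluding: “East is the best bet”.

The simulation gives 47.4%, and 74.3% after east, with east best at 27 points, against 4.3 points for south-west and 2.5 points for north-west.

    solid substrate ⇌ dissolved substrate, rate k1*(cs1 - [dissolved substrate]) while solid is left; crystals form when [dissolved substrate] > cs1 (solubility = 0.280 M, k = 1.11 h⁻¹)
    dissolved substrate + reagent → target (k = 0.645 M⁻¹ h⁻¹)
    reagent → side product (k = 0.0158 h⁻¹)
    reagent ⇌ dormant form (K = 2.35, k = 0.189 h⁻¹)
    reagent → decomposition product (k = 5.23 × 10⁻⁵ h⁻¹)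
    2 solid substrate → self-condensation product (k = 0.329 M⁻¹ h⁻¹)

This flask has not come to rest at 25 h: its φ is 59.3%, above the 54.6% reckoned. The neighbour with 1.6 M of solid substrate, at the same equivalents, shows φ of 46.9% at that hour. Left until 250 h, this flask keeps its self-condensation product at 14.1%, while dormant form falls from 0.0824 M to 0.00150 M, dissolved substrate falls from 38.5% to 17.4%, and side product rises from 0.0244 M to 0.0438 M. Target then reads 68.5%, a φ of 85.6%.

The earlier runs and the new flask are simulated with made-up constants; noise was put on by code.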